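**Plan**
- Numbering used throughout: benzene carbon C1 carries CH2SO2CH3, C2 Br, C3 OH, C4 OH, C5 Br, C6 Br; this arene is the only ring, it is bought intact and no ring is formed.
- Retrosynthesis: cut C5–Br and C6–Br (bromination of the free catechol), then the two O-methyl ethers and the two S=O bonds, then C1–CH2 and C2–Br together across a C1≡C2 aryne.
- Enabling feature: the carbon arm on C1 and the bromine on C2 are ortho neighbours and C2 lies next to the C3 oxygen. A 3-alkoxybenzyne gives exactly this pattern when a carbanion adds to the aryne carbon remote from the oxygen and the aryl metal formed beside the oxygen is brominated.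
- Forward order: 2,3-dimethoxyphenol → carbamate-directed ortho-iodination → 2-iodoaryl sulfonate → aryne carbomagnesiation with CH3SCH2MgCl and bromine quench → sulfone → catechol → bromination of C5 and C6.
- Stereochemistry: none to set; the target is achiral and no stereocentre or defined double bond appears in any intermediate.

Key step: step 6

Remark on the chemistry: Grignard reagent 10 is handled as a prepared, titrated THF solution, so its formation counts as a step of its own.

**Route**

Step 1
Reactants: 1 2,3-dimethoxyphenol; 2 N,N-diethylcarbamoyl chloride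
Product: 3 2,3-dimethoxyphenyl N,N-diethylcarbamate
Conditions: K2CO3, MeCN, reflux
Reagents that add atoms: N,N-diethylcarbamoyl chloride 2, CCN(CC)C(=O)Cl
Why: O-carbamoylation of the potassium phenoxide (nucleophilic acyl substitution) is routine and installs the strongest oxygen-based directing group for the metalation that follows.

Step 2
Reactants: 3 2,3-dimethoxyphenyl N,N-diethylcarbamate
Product: 5 6-iodo-2,3-dimethoxyphenyl N,N-diethylcarbamate, via aryllithium 4 (not isolated)
Conditions: s-BuLi, TMEDA, THF, −78 °C; then I2, THF, −78 °C → rt
Reagents that add atoms: iodine, II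
Why: Directed ortho-metalation, in which the O-carbamate outranks both methoxy groups and has only one free ortho position, so lithiation at −78 °C (cold enough to suppress the anionic ortho-Fries shift) and iodine quench should place iodine next to the carbamate oxygen.

Step 3
Reactants: 5 6-iodo-2,3-dimethoxyphenyl N,N-diethylcarbamate
Product: 6 6-iodo-2,3-dimethoxyphenol
Conditions: NaOH (10 equiv), EtOH/H2O, reflux; then aq HCl
Reagents that add atoms: none
Why: Base-mediated hydrolysis of the aryl carbamate (acyl substitution at the carbonyl, then loss of the carbamate carbon as carbonate) should free the phenol, while the aryl iodide and the methyl ethers are inert to hot ethanolic hydroxide.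

Step 4
Reactants: 6 6-iodo-2,3-dimethoxyphenol; 7 4-chlorobenzenesulfonyl chloride
Product: 8 6-iodo-2,3-dimethoxyphenyl 4-chlorobenzenesulfonate
Conditions: Et3N, DMAP (cat.), CH2Cl2, 0 °C → rt
Reagents that add atoms: 4-chlorobenzenesulfonyl chloride 7, O=S(=O)(Cl)c1ccc(Cl)cc1
Why: O-sulfonylation of the phenol under amine base with DMAP catalysis gives an aryl sulfonate that tolerates an ortho arylmagnesium at −78 °C yet departs on warming.

Step 5
Reactants: 9 chloromethyl methyl sulfide
Product: 10 (methylthio)methylmagnesium chloride
Conditions: Mg turnings, I2 (cat.), THF, 10–20 °C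
Reagents that add atoms: magnesium, [Mg]
Why: Grignard formation by insertion of magnesium into the activated C–Cl bond of the α-chloro sulfide, run at or below 20 °C because the α-thioalkyl reagent is thermally labile, and titrated before use.

Step 6
Reactants: 8 6-iodo-2,3-dimethoxyphenyl 4-chlorobenzenesulfonate; 10 (methylthio)methylmagnesium chloride; 11 1,2-dibromotetrachloroethane
Product: 15 2-bromo-3,4-dimethoxybenzyl methyl sulfide, via arylmagnesium sulfonate 12 (not isolated), via 3,4-dimethoxybenzyne 13 (not isolated), via adduct arylmagnesium 14 (not isolated)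
Conditions: iPrMgCl (1.05 equiv), THF, −78 °C; then 10 (2 equiv), −78 °C → rt; then 11 (3.5 equiv), −78 → 0 °C
Reagents that add atoms: (methylthio)methylmagnesium chloride 10, CSC[Mg]Cl; 1,2-dibromotetrachloroethane 11, BrC(Cl)(Cl)C(Cl)(Cl)Br
Why: Iodine–magnesium exchange at −78 °C turns 8 into arylmagnesium 12, which on warming expels the ortho sulfonate to give aryne 13 (triple bond C1≡C2 in target numbering); Grignard 10 then adds its carbon to C1 and the C2 arylmagnesium 14 is brominated by 11 with loss of tetrachloroethene. The closest known reaction type is the carbomagnesiation of arynes released from 2-iodoaryl sulfonates or 1,2-dihaloarenes by halogen–magnesium exchange, followed by trapping of the new arylmagnesium with a halogen electrophile, and only the α-thioalkyl nucleophile is new. No ring is closed and no stereocentre is formed. The step needs regioselective addition across the aryne: the C3 methoxy group beside the triple bond polarises and distorts it so that the remote carbon C1 is the electrophilic end, the charge building at C2 is stabilised by the adjacent C–O bond and by O→Mg chelation, and C1 has only the unsubstituted C6 as its other neighbour, so carbon should go to C1 and bromine to C2. Chemoselectivity rests on using barely more than one equivalent of iPrMgCl, which is spent as 2-iodopropane before the aryne appears, and an excess of 10, and on carrying the sulfur as a thioether, whose methylene protons are too weakly acidic to destroy 14, whereas a methylsulfonylmethyl group would protonate the arylmagnesium. Enough 11 is added to brominate 14 and the surplus 10 together.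

Step 7
Reactants: 15 2-bromo-3,4-dimethoxybenzyl methyl sulfide
Product: 16 2-bromo-3,4-dimethoxybenzyl methyl sulfone
Conditions: 2KHSO5·KHSO4·K2SO4 (1.5 equiv), MeOH/H2O, 0 °C → rt
Reagents that add atoms: potassium peroxymonosulfate KHSO5, [K+].[O-]S(=O)(=O)OO
Why: Sulfide-to-sulfone oxidation by peroxymonosulfate proceeds through the sulfoxide, spares the aryl bromide and the methyl ethers, and puts the sulfur at its final oxidation level before any electrophilic bromine is used.

Step 8
Reactants: 16 2-bromo-3,4-dimethoxybenzyl methyl sulfone
Product: 17 2-bromo-3,4-dihydroxybenzyl methyl sulfone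
Conditions: BBr3 (4 equiv), CH2Cl2, −78 °C → rt; then H2O
Reagents that add atoms: none
Why: Lewis-acid ether cleavage, in which BBr3 binds each methoxy oxygen, bromide removes the methyl group by SN2 and aqueous work-up hydrolyses the aryl borates to the catechol, with the sulfone and the aryl bromide unaffected.

Step 9
Reactants: 17 2-bromo-3,4-dihydroxybenzyl methyl sulfone
Product: 19 2,5,6-tribromo-3,4-dihydroxybenzyl methyl sulfone (target), via 2,6-dibromo catechol 18 (not isolated)
Conditions: Br2 (2.3 equiv), AcOH, rt; aq NaHSO3 work-up
Reagents that add atoms: bromine, BrBr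
Why: Electrophilic aromatic bromination, in which C6 (para to the C3 hydroxyl) is expected to react first and C5 (ortho to the C4 hydroxyl) second, so both remaining ring positions should be filled while the electron-poor benzylic sulfone methylene is inert to bromine in acid.

**Compound list**
1 | 2,3-dimethoxyphenol | COc1cccc(O)c1OC | starting material
2 | N,N-diethylcarbamoyl chloride | CCN(CC)C(=O)Cl | starting material
3 | 2,3-dimethoxyphenyl N,N-diethylcarbamate | CCN(CC)C(=O)Oc1cccc(OC)c1OC | intermediate
4 | 6-lithio-2,3-dimethoxyphenyl N,N-diethylcarbamate | CCN(CC)C(=O)Oc1c([Li])ccc(OC)c1OC | intermediate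
5 | 6-iodo-2,3-dimethoxyphenyl N,N-diethylcarbamate | CCN(CC)C(=O)Oc1c(I)ccc(OC)c1OC | intermediate
6 | 6-iodo-2,3-dimethoxyphenol | COc1ccc(I)c(O)c1OC | intermediate
7 | 4-chlorobenzenesulfonyl chloride | O=S(=O)(Cl)c1ccc(Cl)cc1 | starting material
8 | 6-iodo-2,3-dimethoxyphenyl 4-chlorobenzenesulfonate | COc1ccc(I)c(OS(=O)(=O)c2ccc(Cl)cc2)c1OC | intermediate
9 | chloromethyl methyl sulfide | CSCCl | starting material
10 | (methylthio)methylmagnesium chloride | CSC[Mg]Cl | intermediate
11 | 1,2-dibromotetrachloroethane | BrC(Cl)(Cl)C(Cl)(Cl)Br | starting material
12 | 2-(4-chlorobenzenesulfonyloxy)-3,4-dimethoxyphenylmagnesium chloride | COc1ccc([Mg]Cl)c(OS(=O)(=O)c2ccc(Cl)cc2)c1OC | intermediate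
13 | 3,4-dimethoxybenzyne (1,2-didehydro-3,4-dimethoxybenzene) | COC1=C(OC)C#CC=C1 | intermediate
14 | 2,3-dimethoxy-6-[(methylthio)methyl]phenylmagnesium chloride | CSCc1ccc(OC)c(OC)c1[Mg]Cl | intermediate
15 | 2-bromo-3,4-dimethoxybenzyl methyl sulfide | CSCc1ccc(OC)c(OC)c1Br | intermediate
16 | 2-bromo-3,4-dimethoxybenzyl methyl sulfone | CS(=O)(=O)Cc1ccc(OC)c(OC)c1Br | intermediate
17 | 2-bromo-3,4-dihydroxybenzyl methyl sulfone | CS(=O)(=O)Cc1ccc(O)c(O)c1Br | intermediate
18 | 2,6-dibromo-3,4-dihydroxybenzyl methyl sulfone | CS(=O)(=O)Cc1c(Br)c(O)c(O)cc1Br | intermediate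
19 | 2,5,6-tribromo-3,4-dihydroxybenzyl methyl sulfone | CS(=O)(=O)Cc1c(Br)c(O)c(O)c(Br)c1Br | target

**Count**
Total steps: 9. Longest linear sequence: 8 steps (steps 1–4 and 6–9 from 1); step 5 is a one-step branch.

**Steps most likely to fail**

1. Step 6. The soft α-thioalkyl Grignard reagent may add to the aryne more slowly than arylmagnesium species 12 and 14 do, so the aryne is lost to self-arylation. Regiocontrol may also erode, and bromination of surplus 10 generates an alkylating agent that can C-alkylate 14 before it is brominated. The fallback sets out from 8 and returns at 16. The aryne is generated from 8 as before but intercepted with methylmagnesium chloride, a plain alkyl Grignard reagent, to give (2,3-dimethoxy-6-methylphenyl)magnesium chloride F1, which 11 brominates to 2-bromo-3,4-dimethoxytoluene F2. Wohl–Ziegler bromination (NBS, AIBN, PhCF3, reflux) should then give 2-bromo-1-(bromomethyl)-3,4-dimethoxybenzene F3, and S-alkylation of sodium methanesulfinate CH3SO2Na by F3 in DMF at 60 °C leads to sulfone 16. The sulfur is thus brought in by SN2 at the sulfone level after the aryne step, so neither 10 nor the oxidation of step 7 is needed.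

2. Step 9. Bromine may oxidise the free catechol to the ortho-quinone, or bromination may stop after the first bromine has entered. The fallback sets out from 16 and returns at 19. The ring is brominated while both oxygens are still methylated: excess Br2 with FeBr3 in CH2Cl2 should take 16 through 2,6-dibromo-3,4-dimethoxybenzyl methyl sulfone F4 to 2,5,6-tribromo-3,4-dimethoxybenzyl methyl sulfone F5, which cannot be oxidised to a quinone. BBr3 in CH2Cl2 then cleaves both ethers to give 19.

3. Step 3. Hydrolysis of the carbamate, flanked on both sides by ortho substituents, may be sluggish, and prolonged heating with base may cost the iodine. The fallback sets out from 1 and returns at 6. An acetal replaces the carbamate as directing group: chloromethyl methyl ether and i-Pr2NEt in CH2Cl2 convert 1 into 1,2-dimethoxy-3-(methoxymethoxy)benzene F6. n-BuLi in THF at 0 °C lithiates ortho to the acetal oxygen to give [3,4-dimethoxy-2-(methoxymethoxy)phenyl]lithium F7, and iodine at −78 °C gives 1-iodo-3,4-dimethoxy-2-(methoxymethoxy)benzene F8. HCl in MeOH at 40 °C removes the acetal under conditions that leave the iodide alone and gives 6.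

**Further compounds**
F1 | step 6 | (2,3-dimethoxy-6-methylphenyl)magnesium chloride | Cc1ccc(OC)c(OC)c1[Mg]Cl
F2 | step 6 | 2-bromo-3,4-dimethoxytoluene | Cc1ccc(OC)c(OC)c1Br
F3 | step 6 | 2-bromo-1-(bromomethyl)-3,4-dimethoxybenzene | BrCc1ccc(OC)c(OC)c1Br
F4 | step 9 | 2,6-dibromo-3,4-dimethoxybenzyl methyl sulfone | CS(=O)(=O)Cc1c(Br)cc(OC)c(OC)c1Br
F5 | step 9 | 2,5,6-tribromo-3,4-dimethoxybenzyl methyl sulfone | CS(=O)(=O)Cc1c(Br)c(Br)c(OC)c(OC)c1Br
F6 | step 3 | 1,2-dimethoxy-3-(methoxymethoxy)benzene | COCOc1cccc(OC)c1OC
F7 | step 3 | [3,4-dimethoxy-2-(methoxymethoxy)phenyl]lithium | COCOc1c([Li])ccc(OC)c1OC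
F8 | step 3 | 1-iodo-3,4-dimethoxy-2-(methoxymethoxy)benzene | COCOc1c(I)ccc(OC)c1OC
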